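(The earlier runs and the new flask are calculated on assumed constants; scatter was added.)

Whether to charge more partner turns on one ratio, so settle that first.

| flask | substrate | partner | remark | time |
|---|---|---|---|---|
| west | 30 mM | 20 mM | run made earlier |  |
| north | 30 mM | 29 mM | run made earlier |  |
| south-west | 15 mM | 39 mM | run made earlier |  |
| flask | 30 mM | 39.0 mM |  | 2.5 min |

| run | time / min | substrate / % | mono adduct / % |
|---|---|---|---|
| west | 0.417 | 84 | 2 |
| west | 0.833 | 71 | 6 |
| west | 1.33 | 57 | 4 |
| west | 1.50 | 55 | 6 |
| west | 2.00 | 48 | 4 |
| west | 2.50 | 39 | 6 |
| north | 0.200 | 91 | 3 |
| north | 0.333 | 86 | 3 |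
| north | 0.500 | 80 | 0 |
| north | 0.833 | 68 | 8 |
| north | 1.50 | 54 | 5 |
| north | 2.50 | 34 | 5 |
| south-west | 0.200 | 91 | 1 |
| south-west | 0.667 | 72 | 4 |
| south-west | 1.33 | 53 | 7 |
| south-west | 2.00 | 40 | 7 |
| south-west | 2.50 | 31 | 7 |

(each reading ± 1.5 percentage points)

- by-product is meant together with its idle adduct
- the earlier runs were read with a standard deviation of 1.5 percentage points
- steps that have been proposed: substrate + partner -> mono adduct + by-product; partner + mono adduct -> double product + by-product; partner + by-product <-> idle adduct; partner + mono adduct -> over-reaction product; substrate <-> dormant form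
- what has gone from substrate into another species counts as reacted, even if it can come back
- the earlier runs do not show how much of partner is bound; that part of a forecast is a guess

1. part of the substrate that has reacted at 2.5 min
2. share of the unused partner that is free and not bound as idle adduct, at 2.5 min

Take the last readings as apparent first-order constants, my own reading with the scatter of the runs: the west run gives 0.377 min⁻¹ and the south-west run 0.468 min⁻¹. A line through them against charged partner leaves 0.280 min⁻¹ at no partner. That gives 0.0173 mM⁻¹, which I call the partner pull, a selectivity factor: substrate's rate by partner routes over its rate into dormant form, per mM of partner. The shared time cancels in the algebra, but the value remains a reading at 2.5 min on charged partner.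

Now build the flask.

1. Main step alone, partner held at its charge: the rate is 0.188 min⁻¹, so c is 37.6%.

2. Add the dormant form: its rate is faster than the partner rate, the split is 0.673, and c rises to 69.0%.

3. Add partner consumption: by my estimate the partner routes take about 8.33 mM of partner in this flask. The south-west run charged half the substrate, so this flask averages about a quarter of that amount less partner. I commit to c of 68.2%.

The forecast says 68% and 70%, with “Dependence on partner is therefore weak.” Its fr is a guess, since the runs do not show bound partner.

The flask gives 66.1% and 76.8%.

    substrate + partner → mono adduct + by-product (k = 0.0720 L mol⁻¹ s⁻¹)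
    partner + mono adduct → double product + by-product (k = 0.140 L mol⁻¹ s⁻¹)
    partner + by-product ⇌ idle adduct, settled at all times (K = 1900 L mol⁻¹)
    partner + mono adduct → over-reaction product (k = 0.470 L mol⁻¹ s⁻¹)
    substrate ⇌ dormant form (K = 6.80, k = 0.00560 s⁻¹)

At the asked time this flask holds 5.47% mono adduct, 3.25% double product and 10.9% over-reaction product against 46.4% dormant form. That is a split of 0.423, or 0.0108 mM⁻¹ of pull, where the runs read 0.0173 mM⁻¹. The neighbour flask, charged with 66 mM of partner, is reckoned at 1.14 from the runs' pull and 0.713 from this flask's. Its end state gives 0.722, and its c is 72.5%.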